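**Plan**

1. Numbering (elemane): cyclohexane C5–C10. C10 carries CH3 (C14) and vinyl (C1=C2); C5 the arm C4(=C3H2)–C15HO; C6 the free OH; C7 the arm C11(=C13H2)–C12, lactonised to the oxygen on C8; C9 the angelate.
2. Enabling feature: the ring neighbours C8 and C9 both carry oxygen on the same face (C8–O equatorial, C9–O axial), a cis-1,2-diol that maps onto reductive coupling of two aldehydes.
3. Cuts, in retrosynthetic order: the angelate C–O and the lactone O–C12 bond (with both allylic oxidation levels); ring bond C8–C9; chain bond C6–C7; chain bond C5–C10; the ester C–O joining two C5 building blocks.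
4. Forward: esterification, then Ireland–Claisen (C5–C10), then allylboration (C6–C7) give the open chain C9–C10–C5–C6–C7–C8. The cyclohexane closes at C8–C9; the γ-lactone closes afterwards by oxidation.
5. Stereochemistry: C5/C10 from a chiral boron E(O)-enolate Claisen through a chair; C6/C7 from a Z-γ-substituted allylboronate (chair, anti-Felkin); C8/C9 from the chair of the pinacol closure; the Z-angelate from angelic acid.

Key step: step 19

Assumption: the (R,R)-bromoborane is written for step 8, its sense of induction being taken from simple allyl esters; should it prove opposite on this ester, the (S,S)-antipode is used with no other change.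

**Route**

Step 1
Reactants: 1 prenyl acetate
Product: 2 (E)-4-hydroxy-3-methylbut-2-en-1-yl acetate
Conditions: SeO2 (cat.), t-BuOOH, CH2Cl2, 0 → 23 °C
Reagents that add atoms: tert-butyl hydroperoxide, CC(C)(C)OO (oxygen donor; transferred through catalytic selenium dioxide, O=[Se]=O)
Why: Riley-type allylic oxidation (ene reaction, then [2,3]-shift) attacks the methyl group trans to the chain of the trisubstituted alkene and should therefore give the (E)-hydroxymethyl isomer.

Step 2
Reactants: 2 (E)-4-hydroxy-3-methylbut-2-en-1-yl acetate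
Product: 3 (E)-3-methyl-4-(triethylsilyloxy)but-2-en-1-yl acetate
Conditions: TESCl, imidazole, CH2Cl2, 0 °C
Reagents that add atoms: chlorotriethylsilane, CC[Si](Cl)(CC)CC
Why: Standard silylation of a primary allylic alcohol masks the future C9 oxygen with a group that can later be removed next to TBS ethers.

Step 3
Reactants: 3 (E)-3-methyl-4-(triethylsilyloxy)but-2-en-1-yl acetate
Product: 4 (E)-3-methyl-4-(triethylsilyloxy)but-2-en-1-ol
Conditions: K2CO3 (0.2 equiv), MeOH, 0 °C
Reagents that add atoms: none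
Why: Carbonate-catalysed transesterification removes the acetate, while a triethylsilyl ether is stable to these mildly basic conditions.

Step 4
Reactants: 5 4-methyl hydrogen itaconate (4-methoxy-2-methylidene-4-oxobutanoic acid)
Product: 7 methyl 3-(hydroxymethyl)but-3-enoate, via mixed carbonic anhydride 6 (not isolated)
Conditions: i-BuOCOCl, N-methylmorpholine, THF, −15 °C; then NaBH4, H2O, 0 °C
Reagents that add atoms: none
Why: Mixed-anhydride activation followed by borohydride reduction converts only the free conjugated carboxylic acid into the allylic alcohol and leaves the methyl ester untouched.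

Step 5
Reactants: 7 methyl 3-(hydroxymethyl)but-3-enoate
Product: 8 methyl 3-[(tert-butyldimethylsilyloxy)methyl]but-3-enoate
Conditions: TBSCl, imidazole, CH2Cl2, 0 → 23 °C
Reagents that add atoms: tert-butyldimethylsilyl chloride, CC(C)(C)[Si](C)(C)Cl
Why: Silylation of the primary allylic alcohol protects the future C15 oxygen and blocks lactonisation onto the ester.

Step 6
Reactants: 8 methyl 3-[(tert-butyldimethylsilyloxy)methyl]but-3-enoate
Product: 9 3-[(tert-butyldimethylsilyloxy)methyl]but-3-enoic acid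
Conditions: LiOH·H2O, THF–H2O, 0 °C; then dilute HCl to pH 4
Reagents that add atoms: lithium hydroxide, [Li+].[OH-]
Why: Saponification at 0 °C, where hydroxide attack at the ester carbonyl is faster than base-induced migration of the β,γ-alkene into conjugation.

Step 7
Reactants: 9 3-[(tert-butyldimethylsilyloxy)methyl]but-3-enoic acid; 4 (E)-3-methyl-4-(triethylsilyloxy)but-2-en-1-ol
Product: 10 (E)-3-methyl-4-(triethylsilyloxy)but-2-en-1-yl 3-[(tert-butyldimethylsilyloxy)methyl]but-3-enoate
Conditions: DCC, DMAP (5 mol %), CH2Cl2, 0 → 23 °C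
Reagents that add atoms: none
Why: Steglich esterification with little DMAP at low temperature joins the two C5 units without isomerising the β,γ-unsaturated acyl group.

Step 8
Reactants: 10 (E)-3-methyl-4-(triethylsilyloxy)but-2-en-1-yl 3-[(tert-butyldimethylsilyloxy)methyl]but-3-enoate
Product: 13 (2S,3S)-2-[3-(tert-butyldimethylsilyloxy)prop-1-en-2-yl]-3-methyl-3-[(triethylsilyloxy)methyl]pent-4-enoic acid, via boron ketene acetal 11 (not isolated), via acyloxyborane 12 (not isolated)
Conditions: (R,R)-2-bromo-4,5-diphenyl-1,3-bis[3,5-bis(trifluoromethyl)phenylsulfonyl]-1,3,2-diazaborolidine, Et3N, toluene–hexane, −78 °C, then 4 °C; aqueous work-up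
Reagents that add atoms: none
Why: Enantioselective Ireland–Claisen rearrangement of a chiral boron ketene acetal: soft enolisation in the non-ionising medium should give the E(O) enolate 11 (C4 arm cis to the allyloxy oxygen), a chair with the (E)-alkene then places the C14 methyl and the C4 arm axial so that C5–C10 forms with the relative configuration of the target, and the C2-symmetric sulfonamide ligand selects the face.

Step 9
Reactants: 13 (2S,3S)-2-[3-(tert-butyldimethylsilyloxy)prop-1-en-2-yl]-3-methyl-3-[(triethylsilyloxy)methyl]pent-4-enoic acid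
Product: 14 (2S,3S)-2-[3-(tert-butyldimethylsilyloxy)prop-1-en-2-yl]-3-methyl-3-[(triethylsilyloxy)methyl]pent-4-en-1-ol
Conditions: LiAlH4, Et2O, 0 → 23 °C
Reagents that add atoms: none
Why: Hydride reduction of the carboxylic acid to the primary alcohol; silyl ethers and unactivated alkenes are inert to LiAlH4.

Step 10
Reactants: 14 (2S,3S)-2-[3-(tert-butyldimethylsilyloxy)prop-1-en-2-yl]-3-methyl-3-[(triethylsilyloxy)methyl]pent-4-en-1-ol
Product: 15 (2S,3S)-2-[3-(tert-butyldimethylsilyloxy)prop-1-en-2-yl]-3-methyl-3-[(triethylsilyloxy)methyl]pent-4-enal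
Conditions: Dess–Martin periodinane, NaHCO3, CH2Cl2, 0 → 23 °C; used directly
Reagents that add atoms: none
Why: Buffered Dess–Martin oxidation gives the C6 aldehyde without base, so the C5 stereocentre (α to the carbonyl and allylic) should not epimerise.

Step 11
Reactants: 16 but-2-yne-1,4-diol
Product: 17 4-(tert-butyldimethylsilyloxy)but-2-yn-1-ol
Conditions: NaH (1 equiv), THF, 23 °C; then TBSCl (1 equiv)
Reagents that add atoms: tert-butyldimethylsilyl chloride, CC(C)(C)[Si](C)(C)Cl
Why: Monosilylation of a symmetrical diol through its sparingly soluble monosodium alkoxide differentiates the future C12 and C8 oxygens.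

Step 12
Reactants: 17 4-(tert-butyldimethylsilyloxy)but-2-yn-1-ol
Product: 19 (Z)-4-(tert-butyldimethylsilyloxy)-3-iodobut-2-en-1-ol, via cyclic alkenylalanate 18 (not isolated)
Conditions: Red-Al, THF, 0 °C; then I2, −78 → 0 °C
Reagents that add atoms: iodine, II
Why: Hydroxyl-directed trans-hydroalumination puts aluminium on the distal alkyne carbon, and iodinolysis with retention gives the Z-iodide with iodine cis to CH2OH.

Step 13
Reactants: 19 (Z)-4-(tert-butyldimethylsilyloxy)-3-iodobut-2-en-1-ol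
Product: 20 (Z)-4-(tert-butyldimethylsilyloxy)-3-iodo-1-(triethylsilyloxy)but-2-ene
Conditions: TESCl, imidazole, CH2Cl2, 0 °C
Reagents that add atoms: chlorotriethylsilane, CC[Si](Cl)(CC)CC
Why: Silylation gives the future C8 oxygen the same triethylsilyl group as C9, so that both can be released together later.

Step 14
Reactants: 20 (Z)-4-(tert-butyldimethylsilyloxy)-3-iodo-1-(triethylsilyloxy)but-2-ene
Product: 21 2-[(E)-2-[(tert-butyldimethylsilyloxy)methyl]-4-(triethylsilyloxy)but-2-en-1-yl]-4,4,5,5-tetramethyl-1,3,2-dioxaborolane (CH2B cis to CH2OTES)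
Conditions: ICH2Bpin, Zn dust, THF, 23 °C; then 20, Pd(PPh3)4 (5 mol %), THF, 40 °C
Reagents that add atoms: 2-(iodomethyl)-4,4,5,5-tetramethyl-1,3,2-dioxaborolane, ICB1OC(C)(C)C(C)(C)O1
Why: Negishi cross-coupling of the borylmethylzinc reagent with the alkenyl iodide proceeds with retention of alkene geometry and so gives the allylboronate with its γ-substituent cis to CH2B, without an alkenyllithium that could undergo silyl migration.

Step 15
Reactants: 15 (2S,3S)-2-[3-(tert-butyldimethylsilyloxy)prop-1-en-2-yl]-3-methyl-3-[(triethylsilyloxy)methyl]pent-4-enal; 21 2-[(E)-2-[(tert-butyldimethylsilyloxy)methyl]-4-(triethylsilyloxy)but-2-en-1-yl]-4,4,5,5-tetramethyl-1,3,2-dioxaborolane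
Product: 23 (5S,6S,7R,10S)-12,15-bis(tert-butyldimethylsilyloxy)-8,9-bis(triethylsilyloxy)-8,9-seco-elema-1,3,11(13)-trien-6-ol, via pinacol borate 22 (not isolated)
Conditions: toluene (1 M), 4 Å MS, 23 → 45 °C; then aq. NaHCO3
Reagents that add atoms: none
Why: Allylboration through a closed six-membered chair: the Z-disposed CH2OTES ends up syn to the new hydroxyl, and the aldehyde should react anti to the quaternary C10 with C5–H turned toward the incoming γ-substituent (anti-Felkin, the usual preference of Z-γ-substituted allylboronates), which sets 6S and 7R.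

Step 16
Reactants: 23 (5S,6S,7R,10S)-12,15-bis(tert-butyldimethylsilyloxy)-8,9-bis(triethylsilyloxy)-8,9-seco-elema-1,3,11(13)-trien-6-ol
Product: 24 (5S,6S,7R,10S)-6,12,15-tris(tert-butyldimethylsilyloxy)-8,9-bis(triethylsilyloxy)-8,9-seco-elema-1,3,11(13)-triene
Conditions: TBSOTf, 2,6-lutidine, CH2Cl2, −78 → 0 °C
Reagents that add atoms: tert-butyldimethylsilyl trifluoromethanesulfonate, CC(C)(C)[Si](C)(C)OS(=O)(=O)C(F)(F)F
Why: The silyl triflate is reactive enough to cap the hindered secondary C6 hydroxyl, which must not be free when C8 becomes an aldehyde.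

Step 17
Reactants: 24 (5S,6S,7R,10S)-6,12,15-tris(tert-butyldimethylsilyloxy)-8,9-bis(triethylsilyloxy)-8,9-seco-elema-1,3,11(13)-triene
Product: 25 (5S,6S,7R,10S)-6,12,15-tris(tert-butyldimethylsilyloxy)-8,9-seco-elema-1,3,11(13)-triene-8,9-diol
Conditions: PPTS (0.3 equiv), MeOH–CH2Cl2, 0 °C
Reagents that add atoms: none
Why: Acid-catalysed methanolysis cleaves primary triethylsilyl ethers much faster than TBS ethers, so only the C8 and C9 hydroxyls should be released.

Step 18
Reactants: 25 (5S,6S,7R,10S)-6,12,15-tris(tert-butyldimethylsilyloxy)-8,9-seco-elema-1,3,11(13)-triene-8,9-diol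
Product: 26 (5S,6S,7S,10S)-6,12,15-tris(tert-butyldimethylsilyloxy)-8,9-seco-elema-1,3,11(13)-triene-8,9-dial
Conditions: Dess–Martin periodinane, NaHCO3, CH2Cl2, 0 → 23 °C; filtered and used at once
Reagents that add atoms: none
Why: Double Dess–Martin oxidation under neutral buffered conditions gives both aldehydes without the amine base that could eliminate the β-silyloxy group or epimerise C7 of the β,γ-unsaturated C8 aldehyde.

Step 19
Reactants: 26 (5S,6S,7S,10S)-6,12,15-tris(tert-butyldimethylsilyloxy)-8,9-seco-elema-1,3,11(13)-triene-8,9-dial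
Product: 28 (5S,6S,7R,8R,9S,10S)-6,12,15-tris(tert-butyldimethylsilyloxy)elema-1,3,11(13)-triene-8,9-diol, via bis-samarium diolate 27 (not isolated)
Conditions: SmI2 (3 equiv, 0.1 M in THF), THF, −78 → −30 °C, slow addition of 26; then sat. aq. NaHCO3
Reagents that add atoms: none
Why: Two single-electron transfers from samarium(II) turn the C8 and C9 aldehydes into samarium-bound ketyls (or one ketyl adds to the samarium-coordinated partner carbonyl) and C8–C9 forms to give diolate 27, protonated on work-up; the closest known reaction type is the SmI2 pinacol cyclisation of 1,6-dialdehydes to cis-cyclohexane-1,2-diols. The cyclohexane C5–C10 closes in the 6-exo-trig mode through a chair in which the vinyl group and the C5 and C7 arms are equatorial and the C10 methyl and C6 silyloxy groups axial on the β-face. Both oxygens are held by samarium(III) on the same side of the new bond, so the diol should be cis. Of the two cis arrangements, the one with C8–O axial would meet the axial methyl and silyloxy groups in 1,3-diaxial fashion, so C8–O is set equatorial (8R) and C9–O axial on the α-face (9S). The step needs carbonyl–carbonyl coupling to outrun ketyl–alkene closure, elimination and enolisation: the only 5-exo option (C8 onto C4) would attack a fully substituted alkene carbon, no leaving group is adjacent to either ketyl carbon, C9 has no α-hydrogen, and the sensitive C8 aldehyde is made under neutral conditions and reduced at once.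

Step 20
Reactants: 28 (5S,6S,7R,8R,9S,10S)-6,12,15-tris(tert-butyldimethylsilyloxy)elema-1,3,11(13)-triene-8,9-diol
Product: 29 (5S,6S,7R,8R,9S,10S)-6-(tert-butyldimethylsilyloxy)elema-1,3,11(13)-triene-8,9,12,15-tetrol
Conditions: HF·pyridine, pyridine, THF, 0 → 23 °C
Reagents that add atoms: none
Why: Buffered HF·pyridine removes the two primary allylic TBS ethers far faster than the secondary C6 ether, which is flanked by two branched carbons.

Step 21
Reactants: 29 (5S,6S,7R,8R,9S,10S)-6-(tert-butyldimethylsilyloxy)elema-1,3,11(13)-triene-8,9,12,15-tetrol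
Product: 32 (5R,6S,7R,8R,9S,10S)-6-(tert-butyldimethylsilyloxy)-9-hydroxy-15-oxoelema-1,3,11(13)-trien-12,8-olide, via dialdehyde diol 30 (not isolated), via lactol 31 (not isolated)
Conditions: activated MnO2 (excess), CH2Cl2, 23 °C
Reagents that add atoms: none
Why: MnO2 oxidises only the two allylic primary alcohols: C15 stops at the enal because C6–O is still silylated, whereas the C12 enal is trapped by the equatorial C8–OH as an allylic lactol and oxidised on to the trans-fused α-methylene-γ-lactone before the slower MnO2 cleavage of the vicinal diol can compete.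

Step 22
Reactants: 32 (5R,6S,7R,8R,9S,10S)-6-(tert-butyldimethylsilyloxy)-9-hydroxy-15-oxoelema-1,3,11(13)-trien-12,8-olide; 33 angelic acid
Product: 35 (5R,6S,7R,8R,9S,10S)-9-angeloyloxy-6-(tert-butyldimethylsilyloxy)-15-oxoelema-1,3,11(13)-trien-12,8-olide, via mixed anhydride 34 (not isolated)
Conditions: 33, 2,4,6-trichlorobenzoyl chloride, Et3N, toluene, 23 °C; then 32, 75 °C (no DMAP)
Reagents that add atoms: none
Why: Yamaguchi esterification through the mixed 2,4,6-trichlorobenzoic anhydride acylates the only free hydroxyl (axial C9–OH) and, without a nucleophilic catalyst, should not isomerise the Z-angelate to the tiglate.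

Step 23
Reactants: 35 (5R,6S,7R,8R,9S,10S)-9-angeloyloxy-6-(tert-butyldimethylsilyloxy)-15-oxoelema-1,3,11(13)-trien-12,8-olide
Product: 36 (5R,6S,7S,8R,9S,10S)-9-angeloyloxy-6-hydroxy-15-oxoelema-1,3,11(13)-trien-12,8-olide (CNP0320538.1)
Conditions: HF·pyridine, THF–MeCN, 0 → 23 °C
Reagents that add atoms: none
Why: Acidic fluoride desilylation frees C6–OH without touching the angelate, the α-methylene lactone or the enal, and because no oxidant is present the C6–OH/C15 aldehyde pair cannot be driven on to a second lactone.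

**Compound list**

1 | prenyl acetate | CC(C)=CCOC(C)=O | starting material
2 | (E)-4-hydroxy-3-methylbut-2-en-1-yl acetate | CC(=O)OC/C=C(\C)CO | intermediate
3 | (E)-3-methyl-4-(triethylsilyloxy)but-2-en-1-yl acetate | CC(=O)OC/C=C(\C)CO[Si](CC)(CC)CC | intermediate
4 | (E)-3-methyl-4-(triethylsilyloxy)but-2-en-1-ol | OC/C=C(\C)CO[Si](CC)(CC)CC | intermediate
5 | 4-methyl hydrogen itaconate | COC(=O)CC(=C)C(=O)O | starting material
6 | isobutyl carbonic mixed anhydride of 5 | COC(=O)CC(=C)C(=O)OC(=O)OCC(C)C | intermediate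
7 | methyl 3-(hydroxymethyl)but-3-enoate | COC(=O)CC(=C)CO | intermediate
8 | methyl 3-[(tert-butyldimethylsilyloxy)methyl]but-3-enoate | COC(=O)CC(=C)CO[Si](C)(C)C(C)(C)C | intermediate
9 | 3-[(tert-butyldimethylsilyloxy)methyl]but-3-enoic acid | OC(=O)CC(=C)CO[Si](C)(C)C(C)(C)C | intermediate
10 | (E)-3-methyl-4-(triethylsilyloxy)but-2-en-1-yl 3-[(tert-butyldimethylsilyloxy)methyl]but-3-enoate | C=C(CO[Si](C)(C)C(C)(C)C)CC(=O)OC/C=C(\C)CO[Si](CC)(CC)CC | intermediate
11 | E(O) boron ketene acetal of 10 with the (R,R)-diazaborolidine (C4 arm trans to O–B) | C=C(CO[Si](C)(C)C(C)(C)C)/C=C(/OB1N(S(=O)(=O)c2cc(C(F)(F)F)cc(C(F)(F)F)c2)[C@H](c2ccccc2)[C@@H](c2ccccc2)N1S(=O)(=O)c1cc(C(F)(F)F)cc(C(F)(F)F)c1)OC/C=C(\C)CO[Si](CC)(CC)CC | intermediate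
12 | acyloxyborane of acid 13 with the (R,R)-diazaborolidine | C=C[C@](C)(CO[Si](CC)(CC)CC)[C@H](C(=C)CO[Si](C)(C)C(C)(C)C)C(=O)OB1N(S(=O)(=O)c2cc(C(F)(F)F)cc(C(F)(F)F)c2)[C@H](c2ccccc2)[C@@H](c2ccccc2)N1S(=O)(=O)c1cc(C(F)(F)F)cc(C(F)(F)F)c1 | intermediate
13 | (2S,3S)-2-[3-(tert-butyldimethylsilyloxy)prop-1-en-2-yl]-3-methyl-3-[(triethylsilyloxy)methyl]pent-4-enoic acid (C6 acid; C5 and C10 set) | C=C[C@](C)(CO[Si](CC)(CC)CC)[C@H](C(=C)CO[Si](C)(C)C(C)(C)C)C(=O)O | intermediate
14 | (2S,3S)-2-[3-(tert-butyldimethylsilyloxy)prop-1-en-2-yl]-3-methyl-3-[(triethylsilyloxy)methyl]pent-4-en-1-ol | C=C[C@](C)(CO[Si](CC)(CC)CC)[C@H](C(=C)CO[Si](C)(C)C(C)(C)C)CO | intermediate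
15 | (2S,3S)-2-[3-(tert-butyldimethylsilyloxy)prop-1-en-2-yl]-3-methyl-3-[(triethylsilyloxy)methyl]pent-4-enal (C6 aldehyde) | C=C[C@](C)(CO[Si](CC)(CC)CC)[C@H](C(=C)CO[Si](C)(C)C(C)(C)C)C=O | intermediate
16 | but-2-yne-1,4-diol | OCC#CCO | starting material
17 | 4-(tert-butyldimethylsilyloxy)but-2-yn-1-ol | OCC#CCO[Si](C)(C)C(C)(C)C | intermediate
18 | sodium cyclic alkenylalanate (1-oxa-2-aluminacyclopent-3-ene ate complex from 17 and Red-Al) | [Na+].COCCO[Al-]1(OCCOC)OC/C=C1/CO[Si](C)(C)C(C)(C)C | intermediate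
19 | (Z)-4-(tert-butyldimethylsilyloxy)-3-iodobut-2-en-1-ol | OC/C=C(\I)CO[Si](C)(C)C(C)(C)C | intermediate
20 | (Z)-4-(tert-butyldimethylsilyloxy)-3-iodo-1-(triethylsilyloxy)but-2-ene | CC[Si](CC)(CC)OC/C=C(\I)CO[Si](C)(C)C(C)(C)C | intermediate
21 | 2-[(E)-2-[(tert-butyldimethylsilyloxy)methyl]-4-(triethylsilyloxy)but-2-en-1-yl]-4,4,5,5-tetramethyl-1,3,2-dioxaborolane (CH2B cis to CH2OTES) | CC[Si](CC)(CC)OC/C=C(\CB1OC(C)(C)C(C)(C)O1)CO[Si](C)(C)C(C)(C)C | intermediate
22 | pinacol borate ester of alcohol 23 | C=C[C@](C)(CO[Si](CC)(CC)CC)[C@H](C(=C)CO[Si](C)(C)C(C)(C)C)[C@H](OB1OC(C)(C)C(C)(C)O1)[C@@H](CO[Si](CC)(CC)CC)C(=C)CO[Si](C)(C)C(C)(C)C | intermediate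
23 | (5S,6S,7R,10S)-12,15-bis(tert-butyldimethylsilyloxy)-8,9-bis(triethylsilyloxy)-8,9-seco-elema-1,3,11(13)-trien-6-ol | C=C[C@](C)(CO[Si](CC)(CC)CC)[C@H](C(=C)CO[Si](C)(C)C(C)(C)C)[C@H](O)[C@@H](CO[Si](CC)(CC)CC)C(=C)CO[Si](C)(C)C(C)(C)C | intermediate
24 | (5S,6S,7R,10S)-6,12,15-tris(tert-butyldimethylsilyloxy)-8,9-bis(triethylsilyloxy)-8,9-seco-elema-1,3,11(13)-triene | C=C[C@](C)(CO[Si](CC)(CC)CC)[C@H](C(=C)CO[Si](C)(C)C(C)(C)C)[C@H](O[Si](C)(C)C(C)(C)C)[C@@H](CO[Si](CC)(CC)CC)C(=C)CO[Si](C)(C)C(C)(C)C | intermediate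
25 | (5S,6S,7R,10S)-6,12,15-tris(tert-butyldimethylsilyloxy)-8,9-seco-elema-1,3,11(13)-triene-8,9-diol | C=C[C@](C)(CO)[C@H](C(=C)CO[Si](C)(C)C(C)(C)C)[C@H](O[Si](C)(C)C(C)(C)C)[C@@H](CO)C(=C)CO[Si](C)(C)C(C)(C)C | intermediate
26 | (5S,6S,7S,10S)-6,12,15-tris(tert-butyldimethylsilyloxy)-8,9-seco-elema-1,3,11(13)-triene-8,9-dial (acyclic C8,C9-dialdehyde) | C=C[C@](C)(C=O)[C@H](C(=C)CO[Si](C)(C)C(C)(C)C)[C@H](O[Si](C)(C)C(C)(C)C)[C@@H](C=O)C(=C)CO[Si](C)(C)C(C)(C)C | intermediate
27 | bis(diiodosamarium(III)) cis-8,9-diolate | C=C[C@]1(C)[C@H](O[Sm](I)I)[C@H](O[Sm](I)I)[C@@H](C(=C)CO[Si](C)(C)C(C)(C)C)[C@@H](O[Si](C)(C)C(C)(C)C)[C@H]1C(=C)CO[Si](C)(C)C(C)(C)C | intermediate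
28 | (5S,6S,7R,8R,9S,10S)-6,12,15-tris(tert-butyldimethylsilyloxy)elema-1,3,11(13)-triene-8,9-diol (cis-8,9-diol) | C=C[C@]1(C)[C@H](O)[C@H](O)[C@@H](C(=C)CO[Si](C)(C)C(C)(C)C)[C@@H](O[Si](C)(C)C(C)(C)C)[C@H]1C(=C)CO[Si](C)(C)C(C)(C)C | intermediate
29 | (5S,6S,7R,8R,9S,10S)-6-(tert-butyldimethylsilyloxy)elema-1,3,11(13)-triene-8,9,12,15-tetrol | C=C[C@]1(C)[C@H](O)[C@H](O)[C@@H](C(=C)CO)[C@@H](O[Si](C)(C)C(C)(C)C)[C@H]1C(=C)CO | intermediate
30 | (5R,6S,7R,8R,9S,10S)-6-(tert-butyldimethylsilyloxy)-8,9-dihydroxyelema-1,3,11(13)-triene-12,15-dial | C=C[C@]1(C)[C@H](O)[C@H](O)[C@@H](C(=C)C=O)[C@@H](O[Si](C)(C)C(C)(C)C)[C@H]1C(=C)C=O | intermediate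
31 | 12,8-lactol of 30 (mixture at C12) | C=C[C@]1(C)[C@H](O)[C@@H]2OC(O)C(=C)[C@H]2[C@@H](O[Si](C)(C)C(C)(C)C)[C@H]1C(=C)C=O | intermediate
32 | (5R,6S,7R,8R,9S,10S)-6-(tert-butyldimethylsilyloxy)-9-hydroxy-15-oxoelema-1,3,11(13)-trien-12,8-olide | C=C[C@]1(C)[C@H](O)[C@@H]2OC(=O)C(=C)[C@H]2[C@@H](O[Si](C)(C)C(C)(C)C)[C@H]1C(=C)C=O | intermediate
33 | angelic acid ((Z)-2-methylbut-2-enoic acid) | C/C=C(/C)C(=O)O | starting material
34 | angelic 2,4,6-trichlorobenzoic anhydride | C/C=C(/C)C(=O)OC(=O)c1c(Cl)cc(Cl)cc1Cl | intermediate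
35 | (5R,6S,7R,8R,9S,10S)-9-angeloyloxy-6-(tert-butyldimethylsilyloxy)-15-oxoelema-1,3,11(13)-trien-12,8-olide | C=C[C@]1(C)[C@H](OC(=O)/C(C)=C\C)[C@@H]2OC(=O)C(=C)[C@H]2[C@@H](O[Si](C)(C)C(C)(C)C)[C@H]1C(=C)C=O | intermediate
36 | (5R,6S,7S,8R,9S,10S)-9-angeloyloxy-6-hydroxy-15-oxoelema-1,3,11(13)-trien-12,8-olide (CNP0320538.1) | C=C[C@]1(C)[C@H](OC(=O)/C(C)=C\C)[C@@H]2OC(=O)C(=C)[C@H]2[C@@H](O)[C@H]1C(=C)C=O | target

**Step count and risks**

Total: 23 steps. Longest linear sequence: 16 steps (steps 4–10 and 15–23 from 5; equally steps 1–3, 7–10 and 15–23 from 1).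

Steps most likely to fail:

Step 8. The soft enolisation may give the wrong enolate geometry, the ligand may discriminate the two faces of this new, hindered ester poorly, or rearrangement to a quaternary carbon may be slow enough for the boron ketene acetal to decay. The fallback sets out from 10 and replaces reagent control by a racemic rearrangement followed by separation on an auxiliary. A lithium/silicon Ireland–Claisen (LDA, Me3SiCl, THF, −78 → 23 °C) should lead through the E(O)-trimethylsilyl ketene acetal F1 and the trimethylsilyl ester F2 to the racemic acid F3 of the same relative configuration. Its pivalic mixed anhydride acylates lithiated (S)-4-benzyloxazolidin-2-one; the two diastereomeric imides are separated by chromatography, and the (2S,3S)-acyl imide F4 is cleaved with LiBH4 to come back to the route at alcohol 14.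

Step 15. Addition to an aldehyde that is α-branched and next to a quaternary carbon may be so slow that C5 epimerises or the aldehyde decomposes before the C–C bond forms. The fallback sets out from 21 and 15 and replaces the thermal boronic-ester addition by a Lewis-acid-triggered one at low temperature. KHF2 in aqueous methanol at 0 °C converts 21 into the potassium allyltrifluoroborate F5. BF3·OEt2 in CH2Cl2 at −78 °C releases the allyldifluoroborane F6, which adds to 15 through the same closed chair to give the difluoroborinate F7 and, after aqueous work-up, comes back to the route at 23.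

Step 19. Coupling through an arrangement in which samarium does not bridge the two oxygens may place the C9 oxygen equatorial, i.e. loss of cis selectivity. The fallback sets out from 26 and corrects C9 by oxidation and reduction. The trans-8,9-diol F8 formed in that case is acetylated at the less hindered C8–OH (Ac2O, pyridine, 0 °C) to the 8-monoacetate F9. The remaining C9–OH is oxidised with Dess–Martin periodinane to the 9-ketone F10. K-Selectride (THF, −78 °C) delivers hydride from the equatorial direction, as with six-ring ketones flanked by a quaternary carbon, to give the axial 9-alcohol F11. Methanolysis of the acetate (K2CO3, MeOH) comes back to the route at 28.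

Further compounds
F1 | step 8 | E(O)-trimethylsilyl ketene acetal of 10 | C=C(CO[Si](C)(C)C(C)(C)C)/C=C(/O[Si](C)(C)C)OC/C=C(\C)CO[Si](CC)(CC)CC
F2 | step 8 | racemic trimethylsilyl ester of the rearranged acid | C=C[C@](C)(CO[Si](CC)(CC)CC)[C@H](C(=C)CO[Si](C)(C)C(C)(C)C)C(=O)O[Si](C)(C)C.C=C[C@@](C)(CO[Si](CC)(CC)CC)[C@@H](C(=C)CO[Si](C)(C)C(C)(C)C)C(=O)O[Si](C)(C)C
F3 | step 8 | racemic acid (13 and its enantiomer) | C=C[C@](C)(CO[Si](CC)(CC)CC)[C@H](C(=C)CO[Si](C)(C)C(C)(C)C)C(=O)O.C=C[C@@](C)(CO[Si](CC)(CC)CC)[C@@H](C(=C)CO[Si](C)(C)C(C)(C)C)C(=O)O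
F4 | step 8 | (S)-4-benzyl-3-[(2S,3S)-acyl]oxazolidin-2-one imide of acid 13 | C=C[C@](C)(CO[Si](CC)(CC)CC)[C@H](C(=C)CO[Si](C)(C)C(C)(C)C)C(=O)N1[C@@H](Cc2ccccc2)COC1=O
F5 | step 15 | potassium allyltrifluoroborate from 21 | CC[Si](CC)(CC)OC/C=C(\C[B-](F)(F)F)CO[Si](C)(C)C(C)(C)C.[K+]
F6 | step 15 | allyldifluoroborane | CC[Si](CC)(CC)OC/C=C(\CB(F)F)CO[Si](C)(C)C(C)(C)C
F7 | step 15 | difluoroborinate of 23 | C=C[C@](C)(CO[Si](CC)(CC)CC)[C@H](C(=C)CO[Si](C)(C)C(C)(C)C)[C@H](OB(F)F)[C@@H](CO[Si](CC)(CC)CC)C(=C)CO[Si](C)(C)C(C)(C)C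
F8 | step 19 | trans-8,9-diol (9-epimer of 28) | C=C[C@]1(C)[C@@H](O)[C@H](O)[C@@H](C(=C)CO[Si](C)(C)C(C)(C)C)[C@@H](O[Si](C)(C)C(C)(C)C)[C@H]1C(=C)CO[Si](C)(C)C(C)(C)C
F9 | step 19 | 8-monoacetate of the trans-diol | C=C[C@]1(C)[C@@H](O)[C@H](OC(C)=O)[C@@H](C(=C)CO[Si](C)(C)C(C)(C)C)[C@@H](O[Si](C)(C)C(C)(C)C)[C@H]1C(=C)CO[Si](C)(C)C(C)(C)C
F10 | step 19 | 8-acetoxy 9-ketone | C=C[C@]1(C)C(=O)[C@H](OC(C)=O)[C@@H](C(=C)CO[Si](C)(C)C(C)(C)C)[C@@H](O[Si](C)(C)C(C)(C)C)[C@H]1C(=C)CO[Si](C)(C)C(C)(C)C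
F11 | step 19 | axial 9-alcohol (8-acetate of 28) | C=C[C@]1(C)[C@H](O)[C@H](OC(C)=O)[C@@H](C(=C)CO[Si](C)(C)C(C)(C)C)[C@@H](O[Si](C)(C)C(C)(C)C)[C@H]1C(=C)CO[Si](C)(C)C(C)(C)C
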